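**Retrosynthetic overview**
1. The target, epicatechin-(4β→6)-epigallocatechin 3,3'-di-O-gallate, comes from one global hydrogenolysis (12 benzyl ethers, one diphenylmethylene ketal, 3 aryl bromides) of a fully protected, halogen-capped dimer.
2. Key disconnection is the interflavan C4(upper)–C6(lower) bond. It is formed at the anode by mediated oxidation of a C4 arylthio group on a 6,8-dibromo epicatechin unit; the C4 cation is taken up from the β face by C6 of a C8-brominated, already galloylated epigallocatechin unit.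
3. Lower unit from (−)-epigallocatechin: A-ring benzylation under borate masking, B-ring 4',5'-ketal, double galloylation (3-OH and 3'-OH), C8 bromination.
4. Upper unit from (−)-epicatechin: benzylation, DDQ oxidation at C4, 6,8-dibromination, O→S exchange at C4.
5. No carbocycle or pyran ring is built; only the temporary dioxole ketal ring is formed. Four of the five stereocentres are bought, and C4 of the upper unit is set in the coupling by C2/C3.

Assumption: (−)-epicatechin, (−)-epigallocatechin and 3,4,5-tris(benzyloxy)benzoic acid are bought; potentials are quoted against SCE and are estimates.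

**Step 1**
Reactants: 1 (−)-epicatechin; 2 benzyl bromide
Product: 3 5,7,3',4'-tetra-O-benzyl-(−)-epicatechin (2R,3R)
Conditions: BnBr (4.4 equiv), K2CO3 (5 equiv), DMF, 0 °C → rt, Ar
Reagents that add atoms: benzyl bromide, BrCc1ccccc1
Why: Williamson etherification under carbonate conditions alkylates only the four phenols and leaves the secondary 3-OH and both stereocentres untouched.

**Step 2**
Reactants: 3 5,7,3',4'-tetra-O-benzyl-(−)-epicatechin; 4 2-ethoxyethanol
Product: 5 (2R,3R,4S)-4-(2-ethoxyethoxy)-5,7,3',4'-tetra-O-benzylepicatechin (4β-ether, 3,4-trans)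
Conditions: DDQ (2 equiv), EtOCH2CH2OH (5 equiv), CH2Cl2, rt
Reagents that add atoms: 2-ethoxyethanol, CCOCCO
Why: DDQ benzylic oxidation (hydride abstraction at C4, the cation being stabilised by O1, O5 and O7) followed by capture by the alcohol anti to the α-oriented 3-OH and 2-aryl groups is the established C4 functionalisation of benzylated flavan-3-ols and gives the 4β-ether.

**Step 3**
Reactants: 5 the 4β-(2-ethoxyethoxy) ether; 6 N-bromosuccinimide
Product: 7 (2R,3R,4S)-6,8-dibromo-4-(2-ethoxyethoxy)-5,7,3',4'-tetra-O-benzylepicatechin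
Conditions: NBS (2.2 equiv), CH2Cl2, −20 °C → rt
Reagents that add atoms: N-bromosuccinimide, O=C1CCC(=O)N1Br
Why: Electrophilic aromatic bromination takes the only two free positions of the phloroglucinol-type A ring well before the catechol B ring, which caps both nucleophilic carbons of the future electrophile so that it cannot self-condense.

**Step 4**
Reactants: 7 the 6,8-dibromo 4β-ether; 8 4-methoxybenzenethiol
Product: 9 (2R,3S,4S)-6,8-dibromo-4-[(4-methoxyphenyl)sulfanyl]-5,7,3',4'-tetra-O-benzylepicatechin (4β-thioether; the 3-descriptor changes only because S outranks O)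
Conditions: 4-MeOC6H4SH (3 equiv), BF3·OEt2 (0.3 equiv), CH2Cl2, −40 → 0 °C
Reagents that add atoms: 4-methoxybenzenethiol, COc1ccc(S)cc1
Why: Lewis acid-promoted SN1 exchange of the benzylic ether through the C4 cation, trapped by the soft thiol on the β face trans to the 3-OH, is the standard entry to 4-thioflavans and installs the easily oxidised arylthio group needed in step 9.

**Step 5**
Reactants: 10 (−)-epigallocatechin; 11 boric acid; 2 benzyl bromide
Product: 14 5,7-di-O-benzyl-(−)-epigallocatechin, via EGC 4',5'-borate potassium salt 12 (not isolated), via 5,7-di-O-benzyl-EGC 4',5'-borate potassium salt 13 (not isolated)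
Conditions: B(OH)3 (1.1 equiv), K2CO3 (3.2 equiv), degassed DMF, rt, 1 h; then BnBr (2.1 equiv), 0 °C → rt; 1 M HCl work-up, Ar
Reagents that add atoms: benzyl bromide, BrCc1ccccc1
Why: Borate-masked Williamson etherification: the pyrogallol B ring is held as an anionic cyclic borate whose remaining 3'-OH is far less acidic (and which is protected from autoxidation), so only the two A-ring phenoxides are benzylated and the acid work-up releases the free pyrogallol.

**Step 6**
Reactants: 14 5,7-di-O-benzyl-(−)-epigallocatechin; 15 dichlorodiphenylmethane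
Product: 16 5,7-di-O-benzyl-4',5'-O-(diphenylmethylene)-(−)-epigallocatechin (2R,3R)
Conditions: Ph2CCl2 (1.2 equiv), K2CO3 (2.5 equiv), MeCN, rt → 50 °C, Ar
Reagents that add atoms: dichlorodiphenylmethane, ClC(Cl)(c1ccccc1)c1ccccc1
Why: Diphenylmethylene ketal formation (double O-alkylation by the gem-dichloride) can only bridge two adjacent phenols, and since the 3',4' and 4',5' pairs are equivalent by rotation of the B ring, one ketal with a single free terminal B-ring OH results.

**Step 7**
Reactants: 16 the ketal; 17 3,4,5-tris(benzyloxy)benzoic acid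
Product: 18 5,7-di-O-benzyl-4',5'-O-(diphenylmethylene)-3,3'-bis-O-[3,4,5-tris(benzyloxy)benzoyl]-(−)-epigallocatechin
Conditions: ArCO2H (2.6 equiv), DCC (2.8 equiv), DMAP (0.5 equiv), CH2Cl2, rt
Reagents that add atoms: 3,4,5-tris(benzyloxy)benzoic acid, OC(=O)c1cc(OCc2ccccc2)c(OCc2ccccc2)c(OCc2ccccc2)c1
Why: Steglich esterification acylates the only two free hydroxyls (axial 3-OH and phenolic 3'-OH), as in standard syntheses of benzylated EGCG, with retention at C3.

**Step 8**
Reactants: 18 the digallate; 6 N-bromosuccinimide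
Product: 19 8-bromo-5,7-di-O-benzyl-4',5'-O-(diphenylmethylene)-3,3'-bis-O-[3,4,5-tris(benzyloxy)benzoyl]-(−)-epigallocatechin
Conditions: NBS (1.05 equiv), CH2Cl2, −20 → 0 °C
Reagents that add atoms: N-bromosuccinimide, O=C1CCC(=O)N1Br
Why: Electrophilic aromatic bromination of 5,7-di-O-benzylflavans is C8-selective and the acylated B ring and gallate rings are much less nucleophilic, so C6 is left as the only nucleophilic carbon.

**Step 9**
Reactants: 9 the 4β-arylthio dibromide (1.3 equiv); 19 the 8-bromo digallate (1.0 equiv)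
Product: 20 [6,8-dibromo-5,7,3',4'-tetra-O-benzylepicatechin]-(4β→6)-[8-bromo-5,7-di-O-benzyl-4',5'-O-(diphenylmethylene)-3,3'-bis-O-(tri-O-benzylgalloyl)epigallocatechin] (upper 2R,3R,4S; lower 2R,3R)
Conditions: undivided cell, graphite-felt anode/Pt cathode, (4-BrC6H4)3N (10 mol%), nBu4NOTf (0.1 M), HFIP (5 equiv), 4 Å MS, CH2Cl2, −30 → 0 °C, +1.10 V vs SCE, ca. 1.2 F/mol
Reagents that add atoms: none
Why: Proposed new method: the anodically generated triarylaminium ion (E° ca. 1.05 V) oxidises only the 4-methoxyphenylthio group of 9 (ca. 1.15 V, all other arenes estimated at ≥ 1.35 V); the sulfide radical cation undergoes mesolytic C4–S cleavage to the C4 benzylic cation (the thiyl radical dimerises); this cation cannot self-condense because C6 and C8 of 9 are brominated and is captured in a Friedel–Crafts step by C6 of 19 (C8 blocked) from the β face anti to the α 3-OH and 2-aryl groups, which sets the 4β (4S) centre, while the released proton is reduced to H2 at the cathode under neutral conditions that spare the ketal; the closest known reaction types are the mediated anodic activation of thioglycosides in electrochemical glycosylation and the Lewis acid-promoted 4→6 coupling of halo-capped flavans.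

**Step 10**
Reactants: 20 the protected tribromo dimer
Product: 21 epicatechin-(4β→6)-epigallocatechin 3,3'-di-O-gallate (target; upper 2R,3R,4S, lower 2R,3R)
Conditions: H2 (1 atm), 20% Pd(OH)2/C, NaOAc (3.3 equiv), THF/MeOH 1:1, rt
Reagents that add atoms: none
Why: Catalytic hydrogenolysis cleaves the twelve benzyl ethers and the diphenylmethylene ketal and reduces the three aryl C–Br bonds in one operation, with acetate buffering the HBr so that neither acid cleavage of the interflavan bond nor base-induced 3'→4' galloyl migration occurs, and the esters and all five stereocentres are untouched.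

**Compound list**
1 | (−)-epicatechin | C1c2c(O)cc(O)cc2O[C@H](c2ccc(O)c(O)c2)[C@@H]1O | starting material
2 | benzyl bromide | BrCc1ccccc1 | starting material
3 | 5,7,3',4'-tetra-O-benzyl-(−)-epicatechin | C1c2c(OCc3ccccc3)cc(OCc3ccccc3)cc2O[C@H](c2ccc(OCc3ccccc3)c(OCc3ccccc3)c2)[C@@H]1O | intermediate
4 | 2-ethoxyethanol | CCOCCO | starting material
5 | (2R,3R,4S)-4-(2-ethoxyethoxy)-5,7,3',4'-tetra-O-benzylepicatechin | CCOCCO[C@H]1c2c(OCc3ccccc3)cc(OCc3ccccc3)cc2O[C@H](c2ccc(OCc3ccccc3)c(OCc3ccccc3)c2)[C@@H]1O | intermediate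
6 | N-bromosuccinimide | O=C1CCC(=O)N1Br | starting material
7 | (2R,3R,4S)-6,8-dibromo-4-(2-ethoxyethoxy)-5,7,3',4'-tetra-O-benzylepicatechin | CCOCCO[C@H]1c2c(OCc3ccccc3)c(Br)c(OCc3ccccc3)c(Br)c2O[C@H](c2ccc(OCc3ccccc3)c(OCc3ccccc3)c2)[C@@H]1O | intermediate
8 | 4-methoxybenzenethiol | COc1ccc(S)cc1 | starting material
9 | (2R,3S,4S)-6,8-dibromo-4-[(4-methoxyphenyl)sulfanyl]-5,7,3',4'-tetra-O-benzylepicatechin | COc1ccc(S[C@H]2c3c(OCc4ccccc4)c(Br)c(OCc4ccccc4)c(Br)c3O[C@H](c3ccc(OCc4ccccc4)c(OCc4ccccc4)c3)[C@@H]2O)cc1 | intermediate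
10 | (−)-epigallocatechin | Oc1cc([C@H]2Oc3cc(O)cc(O)c3C[C@H]2O)cc(O)c1O | starting material
11 | boric acid | OB(O)O | starting material
12 | potassium dihydroxyborate of (−)-epigallocatechin bridging O4' and O5' | [K+].O[B-]5(O)Oc2cc(cc(O)c2O5)[C@H]1Oc2cc(O)cc(O)c2C[C@H]1O | intermediate
13 | potassium dihydroxyborate of 5,7-di-O-benzyl-(−)-epigallocatechin bridging O4' and O5' | [K+].O[B-]5(O)Oc2cc(cc(O)c2O5)[C@H]1Oc2cc(OCc3ccccc3)cc(OCc3ccccc3)c2C[C@H]1O | intermediate
14 | 5,7-di-O-benzyl-(−)-epigallocatechin | Oc1cc([C@H]2Oc3cc(OCc4ccccc4)cc(OCc4ccccc4)c3C[C@H]2O)cc(O)c1O | intermediate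
15 | dichlorodiphenylmethane | ClC(Cl)(c1ccccc1)c1ccccc1 | starting material
16 | 5,7-di-O-benzyl-4',5'-O-(diphenylmethylene)-(−)-epigallocatechin | Oc1cc([C@H]2Oc3cc(OCc4ccccc4)cc(OCc4ccccc4)c3C[C@H]2O)cc2OC(c3ccccc3)(c3ccccc3)Oc12 | intermediate
17 | 3,4,5-tris(benzyloxy)benzoic acid | OC(=O)c1cc(OCc2ccccc2)c(OCc2ccccc2)c(OCc2ccccc2)c1 | starting material
18 | 5,7-di-O-benzyl-4',5'-O-(diphenylmethylene)-3,3'-bis-O-[3,4,5-tris(benzyloxy)benzoyl]-(−)-epigallocatechin | O=C(Oc1cc([C@H]2Oc3cc(OCc4ccccc4)cc(OCc4ccccc4)c3C[C@H]2OC(=O)c2cc(OCc3ccccc3)c(OCc3ccccc3)c(OCc3ccccc3)c2)cc2OC(c3ccccc3)(c3ccccc3)Oc12)c1cc(OCc2ccccc2)c(OCc2ccccc2)c(OCc2ccccc2)c1 | intermediate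
19 | 8-bromo derivative of 18 | O=C(Oc1cc([C@H]2Oc3c(Br)c(OCc4ccccc4)cc(OCc4ccccc4)c3C[C@H]2OC(=O)c2cc(OCc3ccccc3)c(OCc3ccccc3)c(OCc3ccccc3)c2)cc2OC(c3ccccc3)(c3ccccc3)Oc12)c1cc(OCc2ccccc2)c(OCc2ccccc2)c(OCc2ccccc2)c1 | intermediate
20 | protected tribromo (4β→6) dimer (upper 2R,3R,4S; lower 2R,3R) | O=C(Oc1cc([C@H]2Oc3c(Br)c(OCc4ccccc4)c([C@H]4c5c(OCc6ccccc6)c(Br)c(OCc6ccccc6)c(Br)c5O[C@H](c5ccc(OCc6ccccc6)c(OCc6ccccc6)c5)[C@@H]4O)c(OCc4ccccc4)c3C[C@H]2OC(=O)c2cc(OCc3ccccc3)c(OCc3ccccc3)c(OCc3ccccc3)c2)cc2OC(c3ccccc3)(c3ccccc3)Oc12)c1cc(OCc2ccccc2)c(OCc2ccccc2)c(OCc2ccccc2)c1 | intermediate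
21 | epicatechin-(4β→6)-epigallocatechin 3,3'-di-O-gallate (CNP0237700.1) | O=C(Oc1cc([C@H]2Oc3cc(O)c([C@H]4c5c(O)cc(O)cc5O[C@H](c5ccc(O)c(O)c5)[C@@H]4O)c(O)c3C[C@H]2OC(=O)c2cc(O)c(O)c(O)c2)cc(O)c1O)c1cc(O)c(O)c(O)c1 | target

**Step count and risks**
Total steps: 10. Longest linear sequence: 6 (steps 5–10 from 10, or steps 1–4, 9, 10 from 1).

Most likely to fail, with fallbacks:

Step 9 (the proposed anodic coupling). Risks are slow mesolysis to the bromine-deactivated cation, mediator attack on the catechol B ring, or cathodic loss of bromine. The fallback uses known chemistry and sets out from the dibromo ether 7 (thioether 9 is then not needed) together with 19. The two are condensed with BF3·OEt2 or TMSOTf in CH2Cl2 at −78 → −30 °C, the established Lewis acid coupling of halogen-capped flavan units, with the same β-face attack at C6. It comes back to the route at 20 and makes no new compound (none F0).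

Step 5 (borate-masked A-ring benzylation). Risks are benzylation of the B-ring 3'-OH, C-benzylation at C6/C8, or incomplete masking. The fallback sets out from 10 and comes back at 16. The B ring is ketalised first with 15 (K2CO3, MeCN) to give 4',5'-O-(diphenylmethylene)-(−)-epigallocatechin F1. Both free A-ring carbons are then brominated (NBS 2.0 equiv, THF, −40 °C) to give the 6,8-dibromide F2, whose two ortho-bromophenol OH groups (pKa about 7–8) are far more acidic than the lone B-ring 3'-OH (pKa about 10). Only these two are benzylated (BnBr 2.1 equiv, KHCO3, DMF) to give the 5,7-di-O-benzyl-6,8-dibromide F3. Both bromines are then removed by homogeneous Pd(0)/formate hydrodehalogenation (Pd(OAc)2, PPh3, HCO2Na, DMF, 80 °C), which spares benzyl ethers and the ketal, giving 16.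

Step 10 (global hydrogenolysis). Risks are incomplete reduction of the three hindered C–Br bonds, HBr damage to the interflavan bond, or galloyl migration on the freed pyrogallol. The fallback sets out from 20 and ends at 21 in two stages. The bromines are removed first without hydrogenolysis (Pd(OAc)2, SPhos, HCO2Na, DMF, 70 °C) to give the halogen-free dodeca-O-benzyl ketal dimer F4. F4 is then hydrogenolysed under neutral, salt-free conditions (H2, Pd(OH)2/C, THF/MeOH/H2O, rt).

**Further compounds**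
F0 | step 9 | none | none
F1 | step 5 | 4',5'-O-(diphenylmethylene)-(−)-epigallocatechin | Oc1cc([C@H]2Oc3cc(O)cc(O)c3C[C@H]2O)cc2OC(c3ccccc3)(c3ccccc3)Oc12
F2 | step 5 | 6,8-dibromo-4',5'-O-(diphenylmethylene)-(−)-epigallocatechin | Oc1cc([C@H]2Oc3c(Br)c(O)c(Br)c(O)c3C[C@H]2O)cc2OC(c3ccccc3)(c3ccccc3)Oc12
F3 | step 5 | 5,7-di-O-benzyl-6,8-dibromo-4',5'-O-(diphenylmethylene)-(−)-epigallocatechin | Oc1cc([C@H]2Oc3c(Br)c(OCc4ccccc4)c(Br)c(OCc4ccccc4)c3C[C@H]2O)cc2OC(c3ccccc3)(c3ccccc3)Oc12
F4 | step 10 | bromine-free protected (4β→6) dimer (upper 2R,3R,4R; lower 2R,3R) | O=C(Oc1cc([C@H]2Oc3cc(OCc4ccccc4)c([C@H]4c5c(OCc6ccccc6)cc(OCc6ccccc6)cc5O[C@H](c5ccc(OCc6ccccc6)c(OCc6ccccc6)c5)[C@@H]4O)c(OCc4ccccc4)c3C[C@H]2OC(=O)c2cc(OCc3ccccc3)c(OCc3ccccc3)c(OCc3ccccc3)c2)cc2OC(c3ccccc3)(c3ccccc3)Oc12)c1cc(OCc2ccccc2)c(OCc2ccccc2)c(OCc2ccccc2)c1
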